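**Retrosynthetic overview**

1. Target 24 comes from its aryl silyl ether 23 by desilylation. Ring B of 23 is closed last by joining the ring A piece 6 (C1–C6, C10) to the side chain 19 (C7–C9, C11, benzoxazole).
2. Key disconnections: C6–C7 (copper-catalysed sp3–sp3 coupling of a neopentyl-type Grignard reagent with a primary iodide) and C9–C10 (hydrogen-atom-transfer-initiated 6-exo radical closure), both made in one flask.
3. Enabling feature: the quaternary C5 carries C6 and sits next to the C10=C1 bond of a flat cyclohexa-1,4-diene ring A that already holds C3=C4–Me. A C7–C8–C9 chain on C6 can reach C10 only on the face of C6, which is the cis ring fusion (5-Me and 10-H cis). The C9 methyl is the CH2 of a 1,1-disubstituted alkene.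
4. Ring order: benzoxazole first (from 4-methoxyresorcinol), ring A by asymmetric Birch reductive methylation of an o-toluamide, the aryl–C11 bond by aromatic Claisen rearrangement, ring B last.

Key step: step 15

Numbering used below is the decalin numbering of the target: ring A = C1, C2, C3, C4, C5, C10; ring B = C5, C6, C7, C8, C9, C10; C11 = benzylic CH2.

Assumption: in step 2 the (R)-configured auxiliary is taken to direct methylation to the face that gives the (R)-configured quaternary carbon (ortho-alkyl benzamides are expected to alkylate with the facial sense opposite to ortho-alkoxy ones); if the sense is the other one, the amide of the (S)-amine is used with no other change.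

**Route**

Step 1
Reactants: 1 2-methylbenzoyl chloride; 2 (R)-2-(methoxymethyl)pyrrolidine
Product: 3 [(2R)-2-(methoxymethyl)pyrrolidin-1-yl](2-methylphenyl)methanone
Conditions: Et3N, CH2Cl2, 0 °C → rt
Reagents that add atoms: none
Why: N-acylation of the secondary amine by the acid chloride (Schotten–Baumann type), which leaves the amine stereocentre untouched.

Step 2
Reactants: 3
Product: 4 [(1R)-1,2-dimethylcyclohexa-2,5-dien-1-yl][(2R)-2-(methoxymethyl)pyrrolidin-1-yl]methanone
Conditions: K (2.2 equiv), t-BuOH (1 equiv), NH3/THF, −78 °C; then MeI, −78 °C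
Reagents that add atoms: iodomethane, CI
Why: Birch reduction of the benzamide gives the amide enolate of the 1,4-dihydroarene, which is C-methylated at the former ipso carbon under control of the chelating methoxymethylpyrrolidine auxiliary (asymmetric Birch reduction–alkylation), setting C5 and leaving C3=C4–Me and C1=C10 in place.

Step 3
Reactants: 4
Product: 5 [(1R)-1,2-dimethylcyclohexa-2,5-dien-1-yl]methanol
Conditions: LiH2NBH3 (from BH3·NH3 and LiN(i-Pr)2), THF, 0 °C → rt
Reagents that add atoms: none
Why: lithium amidotrihydroborate reduces hindered tertiary amides to primary alcohols with C–N cleavage (amide reduction) and does not touch the isolated alkenes or the quaternary centre.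

Step 4
Reactants: 5
Product: 6 (6R)-6-(iodomethyl)-1,6-dimethylcyclohexa-1,4-diene
Conditions: I2, PPh3, imidazole, toluene, 70 °C, dark
Reagents that add atoms: iodine, II
Why: Appel-type iodination, an SN2 displacement of the alkoxyphosphonium group by iodide at the primary carbon under neutral conditions that avoid ionisation next to the two vinyl groups.

Step 5
Reactants: 7 4-methoxybenzene-1,3-diol
Product: 8 4-methoxy-6-nitrobenzene-1,3-diol
Conditions: HNO3 (1 equiv), AcOH, 0 °C
Reagents that add atoms: nitric acid, O[N+](=O)[O-]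
Why: electrophilic aromatic nitration at the position ortho to one hydroxyl and para to the other, the most activated site that is not flanked by two substituents.

Step 6
Reactants: 8
Product: 10 5-methoxy-2-methyl-1,3-benzoxazol-6-ol, via aminoresorcinol 9 (not isolated)
Conditions: H2 (1 atm), Pd/C, MeC(OEt)3, EtOH, 60 °C
Reagents that add atoms: triethyl orthoacetate, CCOC(C)(OCC)OCC
Why: catalytic hydrogenation of the nitro group and orthoester condensation of the resulting ortho-aminophenol in the same flask (benzoxazole synthesis); only the hydroxyl ortho to nitrogen can close the ring.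

Step 7
Reactants: 11 methyl (2S)-3-hydroxy-2-methylpropanoate
Product: 12 methyl (2S)-3-[(tert-butyldimethylsilyl)oxy]-2-methylpropanoate
Conditions: TBSCl, imidazole, CH2Cl2, rt
Reagents that add atoms: tert-butyldimethylsilyl chloride, CC(C)(C)[Si](C)(C)Cl
Why: standard silylation of the primary alcohol, which does not affect the C8 stereocentre.

Step 8
Reactants: 12
Product: 13 (3S)-4-[(tert-butyldimethylsilyl)oxy]-1-chloro-3-methylbutan-2-one
Conditions: ICH2Cl, MeLi·LiBr, THF/Et2O, −78 °C; then AcOH, −78 °C
Reagents that add atoms: chloroiodomethane, ClCI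
Why: chloromethyllithium made in situ by iodine–lithium exchange adds to the ester to give a tetrahedral alkoxide that is stable at −78 °C and gives the chloromethyl ketone on acidic quench (carbenoid homologation of an ester), without deprotonating the α-stereocentre.

Step 9
Reactants: 13; 10
Product: 14 (3S)-4-[(tert-butyldimethylsilyl)oxy]-1-[(5-methoxy-2-methyl-1,3-benzoxazol-6-yl)oxy]-3-methylbutan-2-one
Conditions: K2CO3, NaI (cat.), acetone, rt
Reagents that add atoms: none
Why: Williamson-type SN2 O-alkylation of the phenoxide by the highly reactive α-chloro ketone under mild base.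

Step 10
Reactants: 14
Product: 15 6-({(3R)-4-[(tert-butyldimethylsilyl)oxy]-3-methyl-2-methylidenebutyl}oxy)-5-methoxy-2-methyl-1,3-benzoxazole
Conditions: Zn, CH2Br2, TiCl4, THF/CH2Cl2, 0 °C → rt
Reagents that add atoms: dibromomethane, BrCBr
Why: Takai–Lombardo methylenation, in which the non-basic zinc/titanium methylene reagent converts the ketone into the 1,1-disubstituted alkene without epimerising the adjacent stereocentre.

Step 11
Reactants: 15
Product: 16 7-{(3R)-4-[(tert-butyldimethylsilyl)oxy]-3-methyl-2-methylidenebutyl}-5-methoxy-2-methyl-1,3-benzoxazol-6-ol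
Conditions: PhNEt2, 190 °C, sealed tube
Reagents that add atoms: none
Why: aromatic Claisen rearrangement ([3,3]-sigmatropic shift, then tautomerisation) to C7, the only free ortho position, which forms the aryl–C11 bond and regenerates the 1,1-disubstituted alkene at C9.

Step 12
Reactants: 16
Product: 17 7-{(3R)-4-[(tert-butyldimethylsilyl)oxy]-3-methyl-2-methylidenebutyl}-5-methoxy-2-methyl-6-[(triisopropylsilyl)oxy]-1,3-benzoxazole
Conditions: TIPSOTf, 2,6-lutidine, CH2Cl2, 0 °C → rt
Reagents that add atoms: triisopropylsilyl trifluoromethanesulfonate, CC(C)[Si](C(C)C)(C(C)C)OS(=O)(=O)C(F)(F)F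
Why: silylation of the hindered phenol with the silyl triflate; the O–H must be masked because it would quench the C9 radical of the key step by 1,5-hydrogen transfer.

Step 13
Reactants: 17
Product: 18 (2R)-4-{5-methoxy-2-methyl-6-[(triisopropylsilyl)oxy]-1,3-benzoxazol-7-yl}-2-methyl-3-methylidenebutan-1-ol
Conditions: CSA (cat.), MeOH/CH2Cl2, 0 °C
Reagents that add atoms: none
Why: acid-catalysed methanolysis cleaves the primary alkyl silyl ether much faster than the hindered aryl triisopropylsilyl ether (selective desilylation).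

Step 14
Reactants: 18
Product: 19 7-[(3R)-4-iodo-3-methyl-2-methylidenebutyl]-5-methoxy-2-methyl-6-[(triisopropylsilyl)oxy]-1,3-benzoxazole
Conditions: I2, PPh3, imidazole, CH2Cl2, 0 °C → rt
Reagents that add atoms: iodine, II
Why: Appel-type iodination of the unhindered primary alcohol by SN2 displacement, which leaves the C8 stereocentre untouched.

Step 15
Reactants: 6; 19
Product: 23 5-methoxy-2-methyl-7-{[(1R,2S,4aR,8aS)-1,2,4a,5-tetramethyl-1,2,3,4,4a,7,8,8a-octahydronaphthalen-1-yl]methyl}-6-[(triisopropylsilyl)oxy]-1,3-benzoxazole, via organolithium 20 (not isolated), via Grignard reagent 21 (not isolated), via coupled diene 22 (not isolated)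
Conditions: 6, t-BuLi (2.1 equiv), Et2O/pentane, −78 °C; MgBr2·OEt2, −78 → 0 °C; then 19, Li2CuCl4 (5 mol%), THF, −20 °C → rt; then EtOH, Fe(acac)3 (1.0 equiv), PhSiH3 (3 equiv), 60 °C, Ar
Reagents that add atoms: none
Why: Iodine–lithium exchange on 6 (done before 19 is added) and transmetalation give the Grignard reagent 21, which has no β-hydrogen, and its copper-catalysed Kumada-type sp3–sp3 coupling with the primary iodide 19 forms C6–C7. Without isolation, Fe(acac)3/PhSiH3 transfers a hydrogen atom to the CH2 end of the 1,1-disubstituted alkene of 22 (Mukaiyama-type metal-hydride hydrogen-atom transfer), the tertiary C9 radical closes ring B by 6-exo-trig attack on C10 of the ring A 1,2-disubstituted alkene, and the C1 radical is reduced by hydrogen-atom abstraction. The closest known reaction types are the copper-catalysed alkyl–alkyl Grignard coupling and the metal-hydride-initiated reductive radical cyclisation of dienes. C10 is set by the tether, because the chain on C6 can reach C10 only on the face of the flat cyclohexadiene that carries C6, which gives the cis ring fusion (10-H cis to 5-Me); C9 is set by a chair-like transition state with the C8 methyl and the larger arylmethyl group equatorial, which puts the new C9 methyl axial and cis to the C8 methyl; C5 and C8 are carried in from 6 and 19. The step needs hydrogen-atom transfer to the 1,1-disubstituted alkene in preference to the tri- and 1,2-disubstituted ring alkenes (the known rate order secures this) and attack at C10 in preference to C4 (C4 bears a methyl group and would give two adjacent quaternary carbons). The silylated phenol removes the one hydrogen donor that could intercept the C9 radical within the molecule.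

Step 16
Reactants: 23
Product: 24 5-methoxy-2-methyl-7-{[(1R,2S,4aR,8aS)-1,2,4a,5-tetramethyl-1,2,3,4,4a,7,8,8a-octahydronaphthalen-1-yl]methyl}-1,3-benzoxazol-6-ol (target)
Conditions: TBAF, THF, 0 °C; then NH4Cl (aq)
Reagents that add atoms: none
Why: fluoride cleaves the aryl silyl ether under mild, non-acidic conditions that affect neither the trisubstituted alkene nor any stereocentre.

**Compound list**

1 | 2-methylbenzoyl chloride | Cc1ccccc1C(Cl)=O | starting material
2 | (R)-2-(methoxymethyl)pyrrolidine | COC[C@H]1CCCN1 | starting material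
3 | [(2R)-2-(methoxymethyl)pyrrolidin-1-yl](2-methylphenyl)methanone | Cc1ccccc1C(=O)N1CCC[C@@H]1COC | intermediate
4 | [(1R)-1,2-dimethylcyclohexa-2,5-dien-1-yl][(2R)-2-(methoxymethyl)pyrrolidin-1-yl]methanone | COC[C@H]1CCCN1C(=O)[C@@]1(C)C(C)=CCC=C1 | intermediate
5 | [(1R)-1,2-dimethylcyclohexa-2,5-dien-1-yl]methanol | OC[C@@]1(C)C(C)=CCC=C1 | intermediate
6 | (6R)-6-(iodomethyl)-1,6-dimethylcyclohexa-1,4-diene | IC[C@@]1(C)C(C)=CCC=C1 | intermediate
7 | 4-methoxybenzene-1,3-diol | COc1ccc(O)cc1O | starting material
8 | 4-methoxy-6-nitrobenzene-1,3-diol | COc1cc([N+](=O)[O-])c(O)cc1O | intermediate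
9 | 4-amino-6-methoxybenzene-1,3-diol | COc1cc(N)c(O)cc1O | intermediate
10 | 5-methoxy-2-methyl-1,3-benzoxazol-6-ol | COc1cc2nc(C)oc2cc1O | intermediate
11 | methyl (2S)-3-hydroxy-2-methylpropanoate | COC(=O)[C@@H](C)CO | starting material
12 | methyl (2S)-3-[(tert-butyldimethylsilyl)oxy]-2-methylpropanoate | COC(=O)[C@@H](C)CO[Si](C)(C)C(C)(C)C | intermediate
13 | (3S)-4-[(tert-butyldimethylsilyl)oxy]-1-chloro-3-methylbutan-2-one | ClCC(=O)[C@@H](C)CO[Si](C)(C)C(C)(C)C | intermediate
14 | (3S)-4-[(tert-butyldimethylsilyl)oxy]-1-[(5-methoxy-2-methyl-1,3-benzoxazol-6-yl)oxy]-3-methylbutan-2-one | COc1cc2nc(C)oc2cc1OCC(=O)[C@@H](C)CO[Si](C)(C)C(C)(C)C | intermediate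
15 | 6-({(3R)-4-[(tert-butyldimethylsilyl)oxy]-3-methyl-2-methylidenebutyl}oxy)-5-methoxy-2-methyl-1,3-benzoxazole | COc1cc2nc(C)oc2cc1OCC(=C)[C@@H](C)CO[Si](C)(C)C(C)(C)C | intermediate
16 | 7-{(3R)-4-[(tert-butyldimethylsilyl)oxy]-3-methyl-2-methylidenebutyl}-5-methoxy-2-methyl-1,3-benzoxazol-6-ol | COc1cc2nc(C)oc2c(CC(=C)[C@@H](C)CO[Si](C)(C)C(C)(C)C)c1O | intermediate
17 | 7-{(3R)-4-[(tert-butyldimethylsilyl)oxy]-3-methyl-2-methylidenebutyl}-5-methoxy-2-methyl-6-[(triisopropylsilyl)oxy]-1,3-benzoxazole | COc1cc2nc(C)oc2c(CC(=C)[C@@H](C)CO[Si](C)(C)C(C)(C)C)c1O[Si](C(C)C)(C(C)C)C(C)C | intermediate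
18 | (2R)-4-{5-methoxy-2-methyl-6-[(triisopropylsilyl)oxy]-1,3-benzoxazol-7-yl}-2-methyl-3-methylidenebutan-1-ol | COc1cc2nc(C)oc2c(CC(=C)[C@@H](C)CO)c1O[Si](C(C)C)(C(C)C)C(C)C | intermediate
19 | 7-[(3R)-4-iodo-3-methyl-2-methylidenebutyl]-5-methoxy-2-methyl-6-[(triisopropylsilyl)oxy]-1,3-benzoxazole | COc1cc2nc(C)oc2c(CC(=C)[C@@H](C)CI)c1O[Si](C(C)C)(C(C)C)C(C)C | intermediate
20 | {[(1R)-1,2-dimethylcyclohexa-2,5-dien-1-yl]methyl}lithium | [Li]C[C@@]1(C)C(C)=CCC=C1 | intermediate
21 | {[(1R)-1,2-dimethylcyclohexa-2,5-dien-1-yl]methyl}magnesium bromide | Br[Mg]C[C@@]1(C)C(C)=CCC=C1 | intermediate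
22 | 7-{(3S)-5-[(1R)-1,2-dimethylcyclohexa-2,5-dien-1-yl]-3-methyl-2-methylidenepentyl}-5-methoxy-2-methyl-6-[(triisopropylsilyl)oxy]-1,3-benzoxazole | COc1cc2nc(C)oc2c(CC(=C)[C@@H](C)CC[C@@]2(C)C(C)=CCC=C2)c1O[Si](C(C)C)(C(C)C)C(C)C | intermediate
23 | 5-methoxy-2-methyl-7-{[(1R,2S,4aR,8aS)-1,2,4a,5-tetramethyl-1,2,3,4,4a,7,8,8a-octahydronaphthalen-1-yl]methyl}-6-[(triisopropylsilyl)oxy]-1,3-benzoxazole | COc1cc2nc(C)oc2c(C[C@]2(C)[C@@H](C)CC[C@@]3(C)C(C)=CCC[C@@H]23)c1O[Si](C(C)C)(C(C)C)C(C)C | intermediate
24 | 5-methoxy-2-methyl-7-{[(1R,2S,4aR,8aS)-1,2,4a,5-tetramethyl-1,2,3,4,4a,7,8,8a-octahydronaphthalen-1-yl]methyl}-1,3-benzoxazol-6-ol | COc1cc2nc(C)oc2c(C[C@]2(C)[C@@H](C)CC[C@@]3(C)C(C)=CCC[C@@H]23)c1O | target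

**Step count and risks**

Total step count: 16 steps. Longest linear sequence: 10 steps (11 to 24 through steps 7–16; the branch from 7 through steps 5, 6 and 9–16 is equally long).

Steps most likely to fail:

Step 15. The 6-exo closure onto an unactivated ring alkene is slow, so the tertiary C9 radical may be reduced or the alkene isomerised before ring closure. Hydrogen may also be abstracted from the bis-allylic C2 methylene, and the two faces of the C9 radical may be poorly distinguished. The fallback makes the same C9 radical in a tin hydride chain whose hydride concentration can be kept low. The coupling stage is worked up on its own and diene 22 is isolated. Markovnikov hydrobromination of its 1,1-disubstituted alkene (Co(acac)2, t-BuOOH, Et3SiH, TsBr) should give the tertiary bromide F1. Slow addition of Bu3SnH with AIBN to F1 in benzene at 80 °C should then allow cyclisation to outrun reduction, and the product is 23.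

Step 4. Substitution at the neopentyl carbon is slow, and any ionisation next to the two vinyl groups would lead to a 1,2-vinyl shift or ring expansion. The fallback avoids a leaving group at C6. Alcohol 5 is oxidised with Dess–Martin periodinane to the aldehyde F2, and iodide 19 is heated with PPh3 in MeCN to give the phosphonium iodide F3. Wittig reaction of F3 (NaN(SiMe3)2, THF, −78 °C) with F2 should give the Z-triene F4. Hydrogen-atom-transfer cyclisation of F4 (Fe(acac)3, PhSiH3, EtOH, 60 °C) should give the bicyclic diene F5. Diimide (2-nitrobenzenesulfonohydrazide, Et3N) should then reduce the cis-disubstituted C6=C7 bond in preference to the trisubstituted C3=C4 bond, which returns the route to 23.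

Step 2. With an ortho-methyl group the enolate methylation may show poor or reversed facial selectivity. The fallback replaces auxiliary control by resolution. Acid chloride 1 is hydrolysed (NaOH, water) to 2-methylbenzoic acid F6. Birch reduction (Li, NH3, THF) followed by MeI should give the racemic 1,2-dimethylcyclohexa-2,5-diene-1-carboxylic acid F7. Crystallisation with one enantiomer of 1-phenylethylamine is expected to give the salt F8 of the (R)-acid (a trial run settles which enantiomer of the amine delivers it), and acidification with HCl gives the (R)-acid F9. Reduction with LiAlH4 returns the route to 5.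

Further compounds
F1 | step 15 | 7-{(3S)-2-bromo-5-[(1R)-1,2-dimethylcyclohexa-2,5-dien-1-yl]-2,3-dimethylpentyl}-5-methoxy-2-methyl-6-[(triisopropylsilyl)oxy]-1,3-benzoxazole (both C9 epimers) | COc1cc2nc(C)oc2c(CC(C)(Br)[C@@H](C)CC[C@@]2(C)C(C)=CCC=C2)c1O[Si](C(C)C)(C(C)C)C(C)C
F2 | step 4 | (1R)-1,2-dimethylcyclohexa-2,5-diene-1-carbaldehyde | O=C[C@@]1(C)C(C)=CCC=C1
F3 | step 4 | [(2R)-4-{5-methoxy-2-methyl-6-[(triisopropylsilyl)oxy]-1,3-benzoxazol-7-yl}-2-methyl-3-methylidenebutyl]triphenylphosphonium iodide | COc1cc2nc(C)oc2c(CC(=C)[C@@H](C)C[P+](c2ccccc2)(c2ccccc2)c2ccccc2)c1O[Si](C(C)C)(C(C)C)C(C)C.[I-]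
F4 | step 4 | Z-triene, the C6=C7 (Z)-alkene analogue of 22 with the same configuration at C5 and C8 | COc1cc2nc(C)oc2c(CC(=C)[C@@H](C)/C=C\[C@@]2(C)C(C)=CCC=C2)c1O[Si](C(C)C)(C(C)C)C(C)C
F5 | step 4 | bicyclic diene, the C6=C7 alkene analogue of 23 with the same configuration at C5, C8, C9 and C10 | COc1cc2nc(C)oc2c(C[C@]2(C)[C@@H](C)C=C[C@@]3(C)C(C)=CCC[C@@H]23)c1O[Si](C(C)C)(C(C)C)C(C)C
F6 | step 2 | 2-methylbenzoic acid | Cc1ccccc1C(=O)O
F7 | step 2 | racemic 1,2-dimethylcyclohexa-2,5-diene-1-carboxylic acid | OC(=O)C1(C)C(C)=CCC=C1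
F8 | step 2 | 1-phenylethylammonium (1R)-1,2-dimethylcyclohexa-2,5-diene-1-carboxylate (the cation, a single enantiomer, is drawn without a stereodescriptor) | CC([NH3+])c1ccccc1.[O-]C(=O)[C@@]1(C)C(C)=CCC=C1
F9 | step 2 | (1R)-1,2-dimethylcyclohexa-2,5-diene-1-carboxylic acid | OC(=O)[C@@]1(C)C(C)=CCC=C1
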